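The C2 acetate and C3 tertiary alcohol are traced to a C2–C3 oxirane, and that oxirane to the C2=C3 alkene of an allylic alcohol whose directing hydroxyl is the hydroxymethyl arm on C3 (the later CH2OAc). One titanium–tartrate oxygen transfer closes the three-membered ring, forms both C–O bonds and fixes C3 and, pending inversion by acetate, C2, while the two trisubstituted side-chain alkenes stay untouched. The substrate is the (Z)-allylic alcohol in which the benzylic C1 and the ketal carbon C4 of the preformed 2,8-dioxabicyclo[3.2.1]octane cage are cis. The cage comes from (R)-linalool, and the arene is carried as a hydroquinone dimethyl ether.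

Key step: step 16

Remark on numbering: C1 is the benzylic CH2, C2 the acetoxy methine, C3 the tertiary carbinol, C4 the ketal carbon, C7 the methyl-bearing bridgehead, C9 the ring CH–O carrying the dienyl chain (C10–C16). Read from the target: C2 R, C3 S, C4 R, C7 R, C9 S, C10=C11 E, with the C9 dienyl group equatorial (exo) on the dioxane ring of the cage.

Abbreviation: Cg = (1R,3S,5R)-3-[(1E)-2,6-dimethylhepta-1,5-dien-1-yl]-5-methyl-2,8-dioxabicyclo[3.2.1]octan-1-yl.

Assumption: (R)-(−)-linalool of high enantiomeric purity is taken as purchasable.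

**Route**

Step 1
Reactants: 1 2,5-dimethoxy-4-methylbenzaldehyde
Product: 2 (2,5-dimethoxy-4-methylphenyl)methanol
Conditions: NaBH4, MeOH, 0 °C
Reagents that add atoms: none
Why: Borohydride reduction of an aromatic aldehyde to the benzylic alcohol is fast and leaves the aryl methyl ethers untouched (carbonyl hydride reduction).

Step 2
Reactants: 2 (2,5-dimethoxy-4-methylphenyl)methanol
Product: 3 1-(bromomethyl)-2,5-dimethoxy-4-methylbenzene
Conditions: PBr3, CH2Cl2, 0 °C
Reagents that add atoms: phosphorus tribromide, BrP(Br)Br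
Why: The electron-rich benzylic alcohol is converted into the bromide by displacement of its phosphite ester (SN2 bromination), and the labile bromide is used at once.

Step 3
Reactants: 3 1-(bromomethyl)-2,5-dimethoxy-4-methylbenzene; 4 prop-2-yn-1-ol
Product: 5 4-(2,5-dimethoxy-4-methylphenyl)but-2-yn-1-ol
Conditions: 4, EtMgBr (2.1 equiv), THF, 0 °C to rt; CuCl (10 mol%); then 3, THF, 55 °C
Reagents that add atoms: none
Why: Double deprotonation gives the alkoxide–alkynyl Grignard, and copper-catalysed alkynyl–benzyl coupling forms the C1–C2 bond at carbon while the magnesium alkoxide stays inert.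

Step 4
Reactants: 5 4-(2,5-dimethoxy-4-methylphenyl)but-2-yn-1-ol
Product: 7 (2Z)-4-(2,5-dimethoxy-4-methylphenyl)-2-iodobut-2-en-1-ol, via vinylstannane 6 (not isolated)
Conditions: Bu3SnH (1.05 equiv), [(C5Me5)RuCl]4 (2 mol%), CH2Cl2, rt; then I2 (1.1 equiv), 0 °C
Reagents that add atoms: iodine, II
Why: Hydroxyl-directed ruthenium-catalysed trans-hydrostannation puts tin on the alkyne carbon next to CH2OH and hydrogen anti to it, and tin–iodine exchange with retention gives the 2-iodo (Z)-alkene, which hydroalumination–iodination (iodine on the distal carbon) would not deliver.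

Step 5
Reactants: 7 (2Z)-4-(2,5-dimethoxy-4-methylphenyl)-2-iodobut-2-en-1-ol
Product: 8 tert-butyl{[(2Z)-4-(2,5-dimethoxy-4-methylphenyl)-2-iodobut-2-en-1-yl]oxy}dimethylsilane
Conditions: t-BuMe2SiCl, imidazole, CH2Cl2, 0 °C to rt
Reagents that add atoms: tert-butyldimethylsilyl chloride, CC(C)(C)[Si](C)(C)Cl
Why: Imidazole-promoted silyl ether formation removes the acidic proton before the later halogen–lithium exchange.

Step 6
Reactants: 9 6-methylhept-5-en-2-one
Product: 11 6-methylhept-5-en-1-yne, via enol phosphate 10 (not isolated)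
Conditions: LiN(iPr)2 (1.05 equiv), THF, −78 °C; ClP(O)(OEt)2; then LiN(iPr)2 (2.3 equiv), −78 °C to rt
Reagents that add atoms: none
Why: Kinetic deprotonation on the methyl side, O-phosphorylation and elimination with excess amide base give the terminal alkyne (Negishi conversion of a methyl ketone into an alkyne via its enol phosphate).

Step 7
Reactants: 11 6-methylhept-5-en-1-yne
Product: 13 (1E)-1-iodo-2,6-dimethylhepta-1,5-diene, via alkenylalane 12 (not isolated)
Conditions: Me3Al (2 equiv), Cp2ZrCl2 (0.25 equiv), CH2Cl2, 0 °C to rt; then I2, THF, −30 to 0 °C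
Reagents that add atoms: trimethylaluminium, C[Al](C)C; iodine, II
Why: Zirconium-catalysed syn-carboalumination (Negishi methylalumination) adds methyl to the internal and aluminium to the terminal alkyne carbon on the same side, and iodinolysis with retention fixes the (E)-trisubstituted alkene.

Step 8
Reactants: 14 (R)-linalool
Product: 16 (5R)-5-ethenyl-5-methyloxolan-2-one, via lactol 15 (not isolated)
Conditions: O3, CH2Cl2, Sudan Red 7B (indicator), −78 °C; PPh3, −78 °C to rt; then TEMPO (10 mol%), PhI(OAc)2, rt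
Reagents that add atoms: ozone, [O-][O+]=O
Why: Ozone cleaves the electron-rich trisubstituted alkene much faster than the vinyl group, the tertiary hydroxyl traps the aldehyde as a lactol, and oxoammonium oxidation gives the lactone with the C7 centre of linalool untouched (ozonolysis, then lactol oxidation).

Step 9
Reactants: 16 (5R)-5-ethenyl-5-methyloxolan-2-one
Product: 17 (5R)-5-(2-hydroxyethyl)-5-methyloxolan-2-one
Conditions: 9-BBN, THF, 0 °C to rt; then NaBO3·4H2O, H2O, rt
Reagents that add atoms: sodium perborate, [Na+].[Na+].O[B-]1(O)OO[B-](O)(O)OO1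
Why: 9-BBN adds anti-Markovnikov to the monosubstituted alkene and reduces a lactone only very slowly, and perborate oxidizes the alkylborane to the primary alcohol under mild conditions (hydroboration–oxidation).

Step 10
Reactants: 17 (5R)-5-(2-hydroxyethyl)-5-methyloxolan-2-one
Product: 18 2-[(2R)-2-methyl-5-oxooxolan-2-yl]acetic acid
Conditions: TEMPO (20 mol%), PhI(OAc)2 (2.2 equiv), MeCN–H2O (1:1), rt
Reagents that add atoms: water, O
Why: Oxoammonium oxidation in water takes the primary alcohol through the aldehyde hydrate to the acid without base, so the β-acyloxy carbonyl intermediate cannot eliminate (TEMPO/iodosobenzene diacetate oxidation).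

Step 11
Reactants: 18 2-[(2R)-2-methyl-5-oxooxolan-2-yl]acetic acid; 13 (1E)-1-iodo-2,6-dimethylhepta-1,5-diene
Product: 22 (5R)-5-[(3E)-4,8-dimethyl-2-oxonona-3,7-dien-1-yl]-5-methyloxolan-2-one, via acid chloride 19 (not isolated), via alkenyllithium 20 (not isolated), via alkenylzinc chloride 21 (not isolated)
Conditions: 18, (COCl)2, DMF (cat.), CH2Cl2, 0 °C to rt, evaporation; 13, t-BuLi (2 equiv), Et2O, −78 °C, then ZnCl2, THF, to 0 °C; both combined, Pd(PPh3)4 (5 mol%), THF, 0 °C to rt
Reagents that add atoms: none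
Why: Palladium-catalysed acylation of the alkenylzinc by the acid chloride (Negishi acylation) forms the C9–C10 bond with retention of alkene geometry, and the organozinc does not attack the lactone.

Step 12
Reactants: 22 (5R)-5-[(3E)-4,8-dimethyl-2-oxonona-3,7-dien-1-yl]-5-methyloxolan-2-one
Product: 23 (5R)-5-[(2S,3E)-2-hydroxy-4,8-dimethylnona-3,7-dien-1-yl]-5-methyloxolan-2-one
Conditions: (R)-2-methyl-CBS-oxazaborolidine (0.5 equiv), catecholborane, toluene, −78 °C
Reagents that add atoms: none
Why: In the oxazaborolidine-catalysed reduction (Corey–Bakshi–Shibata) the alkenyl group acts as the large substituent, so the (R)-catalyst should deliver hydride to the face that makes C9 S, and catecholborane at low temperature spares lactone and alkenes.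

Step 13
Reactants: 23 (5R)-5-[(2S,3E)-2-hydroxy-4,8-dimethylnona-3,7-dien-1-yl]-5-methyloxolan-2-one
Product: 24 (5R)-5-[(2S,3E)-4,8-dimethyl-2-(triethylsilyloxy)nona-3,7-dien-1-yl]-5-methyloxolan-2-one
Conditions: Et3SiCl, imidazole, CH2Cl2, 0 °C
Reagents that add atoms: chlorotriethylsilane, CC[Si](Cl)(CC)CC
Why: Silyl ether formation masks the C9 hydroxyl so that one equivalent of alkenyllithium suffices in the coupling, and the group leaves again in the fluoride–acid step.

Step 14
Reactants: 8 tert-butyl{[(2Z)-4-(2,5-dimethoxy-4-methylphenyl)-2-iodobut-2-en-1-yl]oxy}dimethylsilane; 24 (5R)-5-[(2S,3E)-4,8-dimethyl-2-(triethylsilyloxy)nona-3,7-dien-1-yl]-5-methyloxolan-2-one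
Product: 26 (2Z,7R,9S,10E)-3-{[tert-butyl(dimethyl)silyl]oxymethyl}-1-(2,5-dimethoxy-4-methylphenyl)-7-hydroxy-7,11,15-trimethyl-9-(triethylsilyloxy)hexadeca-2,10,14-trien-4-one, via alkenyllithium 25 (not isolated)
Conditions: 8 (1.2 equiv), t-BuLi (2.4 equiv), Et2O, −78 °C; then 24, THF, −78 °C; AcOH, −78 °C
Reagents that add atoms: none
Why: Iodine–lithium exchange with retention gives the alkenyllithium, which should add once to the lactone carbonyl because the lithium lactolate survives at −78 °C until the quench (acylation of an organolithium by a lactone); the product is in equilibrium with its cyclic hemiketal and is used at once.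

Step 15
Reactants: 26 the hydroxy enone of step 14
Product: 27 (2Z)-4-(2,5-dimethoxy-4-methylphenyl)-2-Cg-but-2-en-1-ol
Conditions: HF·pyridine, pyridine, THF, 0 °C to rt; then PPTS (cat.), 4 Å MS, CH2Cl2, rt
Reagents that add atoms: none
Why: Fluoride removes both silyl ethers and mild acid closes the C7 and C9 hydroxyls onto the C4 carbonyl under thermodynamic control (desilylative intramolecular ketalization), C4 being fixed by the bridge from C7 and the C9 dienyl group ending equatorial.

Step 16
Reactants: 27 (2Z)-4-(2,5-dimethoxy-4-methylphenyl)-2-Cg-but-2-en-1-ol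
Product: 28 [(2S,3S)-3-(2,5-dimethoxy-4-methylbenzyl)-2-Cg-oxiran-2-yl]methanol
Conditions: Ti(OiPr)4 (0.3 equiv), L-(+)-diisopropyl tartrate (0.36 equiv), t-BuOOH (2 equiv, in isooctane), 4 Å MS, CH2Cl2, −20 °C
Reagents that add atoms: tert-butyl hydroperoxide, CC(C)(C)OO
Why: The primary allylic alkoxide and tert-butyl hydroperoxide are held on the titanium–tartrate dimer, and the peroxide oxygen is passed to one face of the C2=C3 double bond (Katsuki–Sharpless asymmetric epoxidation of a 2,3-disubstituted allylic alcohol with no substituent cis to CH2OH, a favourable class). The oxirane closes in that single concerted, suprafacial oxygen-atom transfer, both C–O bonds forming together, so the ring arises by one-atom addition and not by a stepwise exo or endo closure. C3 is controlled by the alkene face that L-(+)-diisopropyl tartrate selects, and C2 by the same face together with the fixed (Z)-geometry, which keeps C1 and C4 cis on the ring and gives the (2S,3S)-epoxide. The step needs chemoselectivity over the two trisubstituted side-chain alkenes, secured because only C2=C3 is allylic to a free hydroxyl, and face selectivity that overrides any bias of the chiral cage at C4, secured by reagent control, which normally dominates for primary allylic alcohols. The quaternary ketal carbon on the carbinol-bearing alkene carbon is expected to slow oxygen transfer, hence the high catalyst loading and the sieves.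

Step 17
Reactants: 28 [(2S,3S)-3-(2,5-dimethoxy-4-methylbenzyl)-2-Cg-oxiran-2-yl]methanol
Product: 29 (2R,3S)-1-(2,5-dimethoxy-4-methylphenyl)-3,4-dihydroxy-3-Cg-butan-2-yl acetate
Conditions: Ti(OiPr)4 (1.5 equiv), AcOH (3 equiv), CH2Cl2, rt
Reagents that add atoms: acetic acid, CC(=O)O
Why: The titanium alkoxide of the epoxy alcohol activates the oxirane and delivers acetate to C2, the carbon remote from the hydroxymethyl group and the only epoxide carbon that is not quaternary, with inversion (titanium-mediated regioselective opening of a 2,3-epoxy alcohol by a carboxylic acid).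

Step 18
Reactants: 29 (2R,3S)-1-(2,5-dimethoxy-4-methylphenyl)-3,4-dihydroxy-3-Cg-butan-2-yl acetate
Product: 30 (2R,3S)-1-(2,5-dimethoxy-4-methylphenyl)-3-hydroxy-3-Cg-butane-2,4-diyl diacetate
Conditions: Ac2O, pyridine, DMAP (cat.), CH2Cl2, 0 °C
Reagents that add atoms: acetic anhydride, CC(=O)OC(C)=O
Why: The primary hydroxyl (and any secondary hydroxyl freed by acetyl migration) is esterified while the hindered tertiary C3 hydroxyl stays free (selective acetylation).

Step 19
Reactants: 30 (2R,3S)-1-(2,5-dimethoxy-4-methylphenyl)-3-hydroxy-3-Cg-butane-2,4-diyl diacetate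
Product: 32 (2R,3S)-1-(2,5-dihydroxy-4-methylphenyl)-3-hydroxy-3-Cg-butane-2,4-diyl diacetate, via quinone 31 (not isolated)
Conditions: (NH4)2Ce(NO3)6 (2.5 equiv), MeCN–H2O, 0 °C; then EtOAc, aqueous Na2S2O4, rt
Reagents that add atoms: water, O
Why: Tetravalent cerium oxidizes the hydroquinone dimethyl ether to the quinone with loss of methanol faster than it attacks the alkenes (oxidative demethylation), and dithionite then reduces the quinone to the hydroquinone in the same flask.

**Compound list**

1 | 2,5-dimethoxy-4-methylbenzaldehyde | COc1cc(C)c(OC)cc1C=O | starting material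
2 | (2,5-dimethoxy-4-methylphenyl)methanol | COc1cc(C)c(OC)cc1CO | intermediate
3 | 1-(bromomethyl)-2,5-dimethoxy-4-methylbenzene | COc1cc(C)c(OC)cc1CBr | intermediate
4 | prop-2-yn-1-ol (propargyl alcohol) | OCC#C | starting material
5 | 4-(2,5-dimethoxy-4-methylphenyl)but-2-yn-1-ol | OCC#CCc1cc(OC)c(C)cc1OC | intermediate
6 | (2Z)-4-(2,5-dimethoxy-4-methylphenyl)-2-(tributylstannyl)but-2-en-1-ol | OC/C(=C/Cc1cc(OC)c(C)cc1OC)[Sn](CCCC)(CCCC)CCCC | intermediate
7 | (2Z)-4-(2,5-dimethoxy-4-methylphenyl)-2-iodobut-2-en-1-ol | OC/C(I)=C/Cc1cc(OC)c(C)cc1OC | intermediate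
8 | tert-butyl{[(2Z)-4-(2,5-dimethoxy-4-methylphenyl)-2-iodobut-2-en-1-yl]oxy}dimethylsilane | CC(C)(C)[Si](C)(C)OC/C(I)=C/Cc1cc(OC)c(C)cc1OC | intermediate
9 | 6-methylhept-5-en-2-one | CC(=O)CCC=C(C)C | starting material
10 | diethyl 6-methylhepta-1,5-dien-2-yl phosphate | C=C(CCC=C(C)C)OP(=O)(OCC)OCC | intermediate
11 | 6-methylhept-5-en-1-yne | C#CCCC=C(C)C | intermediate
12 | [(1E)-2,6-dimethylhepta-1,5-dien-1-yl]dimethylalane | C[Al](C)/C=C(\C)CCC=C(C)C | intermediate
13 | (1E)-1-iodo-2,6-dimethylhepta-1,5-diene | I/C=C(\C)CCC=C(C)C | intermediate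
14 | (R)-linalool, (3R)-3,7-dimethylocta-1,6-dien-3-ol | CC(C)=CCC[C@](C)(C=C)O | starting material
15 | (5R)-5-ethenyl-5-methyloxolan-2-ol (anomer mixture) | OC1CC[C@](C)(C=C)O1 | intermediate
16 | (5R)-5-ethenyl-5-methyloxolan-2-one | O=C1CC[C@](C)(C=C)O1 | intermediate
17 | (5R)-5-(2-hydroxyethyl)-5-methyloxolan-2-one | O=C1CC[C@](C)(CCO)O1 | intermediate
18 | 2-[(2R)-2-methyl-5-oxooxolan-2-yl]acetic acid | O=C1CC[C@](C)(CC(=O)O)O1 | intermediate
19 | 2-[(2R)-2-methyl-5-oxooxolan-2-yl]acetyl chloride | O=C1CC[C@](C)(CC(=O)Cl)O1 | intermediate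
20 | [(1E)-2,6-dimethylhepta-1,5-dien-1-yl]lithium | [Li]/C=C(\C)CCC=C(C)C | intermediate
21 | chloro[(1E)-2,6-dimethylhepta-1,5-dien-1-yl]zinc | Cl[Zn]/C=C(\C)CCC=C(C)C | intermediate
22 | (5R)-5-[(3E)-4,8-dimethyl-2-oxonona-3,7-dien-1-yl]-5-methyloxolan-2-one | O=C1CC[C@](C)(CC(=O)/C=C(\C)CCC=C(C)C)O1 | intermediate
23 | (5R)-5-[(2S,3E)-2-hydroxy-4,8-dimethylnona-3,7-dien-1-yl]-5-methyloxolan-2-one | O=C1CC[C@](C)(C[C@H](O)/C=C(\C)CCC=C(C)C)O1 | intermediate
24 | (5R)-5-[(2S,3E)-4,8-dimethyl-2-(triethylsilyloxy)nona-3,7-dien-1-yl]-5-methyloxolan-2-one | O=C1CC[C@](C)(C[C@H](O[Si](CC)(CC)CC)/C=C(\C)CCC=C(C)C)O1 | intermediate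
25 | alkenyllithium from 8 (lithium in place of iodine, C1 cis to lithium) | CC(C)(C)[Si](C)(C)OC/C([Li])=C/Cc1cc(OC)c(C)cc1OC | intermediate
26 | (2Z,7R,9S,10E)-3-{[tert-butyl(dimethyl)silyl]oxymethyl}-1-(2,5-dimethoxy-4-methylphenyl)-7-hydroxy-7,11,15-trimethyl-9-(triethylsilyloxy)hexadeca-2,10,14-trien-4-one | CC(C)(C)[Si](C)(C)OC/C(=C/Cc1cc(OC)c(C)cc1OC)C(=O)CC[C@@](C)(O)C[C@H](O[Si](CC)(CC)CC)/C=C(\C)CCC=C(C)C | intermediate
27 | (2Z)-4-(2,5-dimethoxy-4-methylphenyl)-2-Cg-but-2-en-1-ol | OC/C(=C/Cc3cc(OC)c(C)cc3OC)[C@]12CC[C@](C)(C[C@@H](/C=C(\C)CCC=C(C)C)O1)O2 | intermediate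
28 | [(2S,3S)-3-(2,5-dimethoxy-4-methylbenzyl)-2-Cg-oxiran-2-yl]methanol | OC[C@@]3(O[C@H]3Cc4cc(OC)c(C)cc4OC)[C@]12CC[C@](C)(C[C@@H](/C=C(\C)CCC=C(C)C)O1)O2 | intermediate
29 | (2R,3S)-1-(2,5-dimethoxy-4-methylphenyl)-3,4-dihydroxy-3-Cg-butan-2-yl acetate | OC[C@](O)([C@@H](Cc3cc(OC)c(C)cc3OC)OC(C)=O)[C@]12CC[C@](C)(C[C@@H](/C=C(\C)CCC=C(C)C)O1)O2 | intermediate
30 | (2R,3S)-1-(2,5-dimethoxy-4-methylphenyl)-3-hydroxy-3-Cg-butane-2,4-diyl diacetate | CC(=O)OC[C@](O)([C@@H](Cc3cc(OC)c(C)cc3OC)OC(C)=O)[C@]12CC[C@](C)(C[C@@H](/C=C(\C)CCC=C(C)C)O1)O2 | intermediate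
31 | (2R,3S)-3-hydroxy-1-(4-methyl-3,6-dioxocyclohexa-1,4-dien-1-yl)-3-Cg-butane-2,4-diyl diacetate | CC(=O)OC[C@](O)([C@@H](CC3=CC(=O)C(C)=CC3=O)OC(C)=O)[C@]12CC[C@](C)(C[C@@H](/C=C(\C)CCC=C(C)C)O1)O2 | intermediate
32 | (2R,3S)-1-(2,5-dihydroxy-4-methylphenyl)-3-hydroxy-3-Cg-butane-2,4-diyl diacetate | CC(=O)OC[C@](O)([C@@H](Cc1cc(O)c(C)cc1O)OC(C)=O)[C@]12CC[C@](C)(C[C@@H](/C=C(\C)CCC=C(C)C)O1)O2 | target

**Count and risks**

Total step count: 19. Longest linear sequence: 12 steps (steps 8 to 19, from (R)-linalool).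

Step 16 (key step). What may go wrong: slow oxygen transfer because the quaternary ketal carbon crowds the titanium–tartrate pocket, loss of facial selectivity if cage and tartrate are a mismatched pair, and opening of the epoxy alcohol on titanium during a long reaction. Fallback: setting out from 27, the epoxidation would be run with a vanadium catalyst carrying a chiral C2-symmetric bis-hydroxamic acid ligand (VO(OiPr)3, ligand, aqueous t-BuOOH, toluene, 0 °C). This is a hydroxyl-directed, ligand-accelerated system with a smaller metal centre that accepts hindered 2,3-disubstituted allylic alcohols. The ligand enantiomer that delivers oxygen to the same face is chosen, and the route is rejoined at 28 with no new intermediate.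

Step 17. What may go wrong: participation of the electron-rich ring or of its ortho methoxy oxygen in the opening at C2 (five-membered ring closure with loss of the methyl group, or a bridged arenium path that erodes inversion), and loss of the acetyl group by transesterification. Fallback: setting out from 28, the arene would be deactivated first. Oxidation with (NH4)2Ce(NO3)6 in MeCN–H2O at 0 °C should give the quinone epoxy alcohol F1, whose ring no longer participates. Opening with Ti(OiPr)4 and AcOH should then give the quinone diol monoacetate F2. Acetylation of the primary hydroxyl (Ac2O, pyridine, 0 °C) leads to 31, where the route is rejoined for the dithionite reduction to 32.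

Step 14. What may go wrong: a second addition of the alkenyllithium to the ring-opened ketone, enolization of the lactone, loss of silanolate from the β-silyloxy alkenyllithium, or isomerization of the enone in which C1 is cis to the carbonyl before it is ketalized. Fallback: setting out from 24, i-Bu2AlH (CH2Cl2, −78 °C) would give the lactol F3. Its open hydroxy aldehyde form would be coupled with iodide 8 under Nozaki–Hiyama–Kishi conditions (CrCl2, NiCl2 cat., DMSO–THF, rt), which keep the alkene geometry and cannot over-add, to give the diol F4 as a mixture of C4 epimers. MnO2 (CH2Cl2, rt) would oxidize only the allylic secondary alcohol and return the route to 26.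

Further compounds
F0 | step 16 | none | none
F1 | step 17 | 2-{[(2S,3S)-3-(hydroxymethyl)-3-Cg-oxiran-2-yl]methyl}-5-methylcyclohexa-2,5-diene-1,4-dione | OC[C@@]3(O[C@H]3CC4=CC(=O)C(C)=CC4=O)[C@]12CC[C@](C)(C[C@@H](/C=C(\C)CCC=C(C)C)O1)O2
F2 | step 17 | (2R,3S)-3,4-dihydroxy-1-(4-methyl-3,6-dioxocyclohexa-1,4-dien-1-yl)-3-Cg-butan-2-yl acetate | OC[C@](O)([C@@H](CC3=CC(=O)C(C)=CC3=O)OC(C)=O)[C@]12CC[C@](C)(C[C@@H](/C=C(\C)CCC=C(C)C)O1)O2
F3 | step 14 | (5R)-5-[(2S,3E)-4,8-dimethyl-2-(triethylsilyloxy)nona-3,7-dien-1-yl]-5-methyloxolan-2-ol (anomer mixture) | OC1CC[C@](C)(C[C@H](O[Si](CC)(CC)CC)/C=C(\C)CCC=C(C)C)O1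
F4 | step 14 | (2Z,7R,9S,10E)-3-{[tert-butyl(dimethyl)silyl]oxymethyl}-1-(2,5-dimethoxy-4-methylphenyl)-7,11,15-trimethyl-9-(triethylsilyloxy)hexadeca-2,10,14-triene-4,7-diol (C4 epimers) | CC(C)(C)[Si](C)(C)OC/C(=C/Cc1cc(OC)c(C)cc1OC)C(O)CC[C@@](C)(O)C[C@H](O[Si](CC)(CC)CC)/C=C(\C)CCC=C(C)C
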